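## Retrosynthetic overview
1. 22 ⇐ 21 by one global hydrogenolysis (6 benzyl groups, 2 aryl bromides). The biomimetic catechin-quinone/gallic acid oxidative coupling is deliberately not used.
2. 21 ⇐ 16 by C6 hydroxylation, oxidation and tautomerisation to the tropolone. 16 ⇐ 10 by enol triflate carbonylation, so the carboxyl carbon comes from CO.
3. Key step, 10 ⇐ 5 + cyclopentane-1,3-dione. A ring-B 5',6'-aryne inserts into a C–C σ-bond of the dione and forms C4a–C5 and C9–C9a in one operation (five-ring to seven-ring expansion).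
4. 5 ⇐ (+)-catechin by perbenzylation and tribromination. The 6-Br and 8-Br are traceless A-ring blocking groups and 6'-Br is the aryne trigger. C2 (R) and C3 (S) come from the chiral pool and are never touched.
5. Ring order: A, C and B are bought, the seven-membered carbocycle forms in step 3, and it is aromatised to the tropolone in step 7.

Assumption: the SMILES decodes to (2R,3S), the 2,3-trans arrangement of (+)-catechin, so the target is theaflavic acid; LiTMP is used as the commercial solid.

Locants: primed numbers refer to catechin ring B. From compound 10 on, the new bicycle has benzo[7]annulene locants: C1 carries the chroman, C3/C4 the catechol oxygens, C5 the ketone and C8 the carboxyl.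

## Route

Step 1
Reactants: 1 (+)-catechin; 2 benzyl bromide
Product: 3 penta-O-benzyl-(+)-catechin [(2R,3S)-3,5,7-tris(benzyloxy)-2-[3,4-bis(benzyloxy)phenyl]chroman]
Conditions: NaH (6 equiv), BnBr (6 equiv), DMF, −10 °C → rt
Reagents that add atoms: benzyl bromide BrCc1ccccc1
Why: Williamson etherification of the four phenoxides and the C3 alkoxide touches no bond at C2 or C3, and fast O-alkylation at low temperature caps the 4'-phenoxide before ring C can open through a quinone methide, so the (2R,3S) centres are carried over unchanged.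

Step 2
Reactants: 3 penta-O-benzyl-(+)-catechin; 4 N-bromosuccinimide
Product: 5 6,8,6'-tribromide [(2R,3S)-3,5,7-tris(benzyloxy)-6,8-dibromo-2-[4,5-bis(benzyloxy)-2-bromophenyl]chroman]
Conditions: NBS (3.2 equiv), CH2Cl2/MeCN, −20 °C → rt, dark
Reagents that add atoms: N-bromosuccinimide O=C1CCC(=O)N1Br
Why: Electrophilic aromatic bromination follows ring nucleophilicity (C8 and C6 of the phloroglucinol ring first, then the B-ring carbon para to 3'-OBn, C6'), which leaves A-ring bromines with no ortho hydrogen and a 6'-bromine with exactly one (H5').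

Step 3
Reactants: 5 6,8,6'-tribromide; 6 cyclopentane-1,3-dione
Product: 10 1-[(2R,3S)-3,5,7-tris(benzyloxy)-6,8-dibromochroman-2-yl]-3,4-bis(benzyloxy)-6,7-dihydro-5H-benzo[7]annulene-5,8(9H)-dione, via lithium enolate 7 (not isolated), via aryne 8 (not isolated), via cyclobutenoxide 9 (not isolated)
Conditions: 6 (2 equiv), LiTMP (2 equiv), THF, −78 → 0 °C; add 5, −78 °C; LiTMP (1.3 equiv) dropwise, → rt; 1 M HCl
Reagents that add atoms: cyclopentane-1,3-dione O=C1CCC(=O)C1
Why: Proposed new method: LiTMP removes H5', the only hydrogen flanked by Br and OBn, and loss of LiBr gives aryne 8 (classical dehydrohalogenative aryne formation as for 4-bromoveratrole); the carbon of enolate 7 adds to C6', the aryne carbon distal to the inductively withdrawing 4'-OBn (distortion control as in 3-alkoxyarynes); the C5' aryl anion closes on the neighbouring C=O to give 9, and fragmentation of this strained alkoxide inserts the arene into the C1–C2 bond of the symmetric dione; this is the known aryne acyl-alkylation/σ-insertion ring expansion of cyclic 1,3-diketones, run here on a base-generated rather than fluoride-generated aryne, with C2 and C3 as spectators.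

Step 4
Reactants: 10 ring-expanded 5,8-dione; 11 N-phenylbis(trifluoromethanesulfonimide)
Product: 13 1-[(2R,3S)-3,5,7-tris(benzyloxy)-6,8-dibromochroman-2-yl]-3,4-bis(benzyloxy)-5-oxo-6,7-dihydro-5H-benzo[7]annulen-8-yl trifluoromethanesulfonate, via potassium enolate 12 (not isolated)
Conditions: KHMDS (1.0 equiv), THF, −78 → 0 °C; PhNTf2, 0 °C; aq NH4Cl
Reagents that add atoms: N-phenylbis(trifluoromethanesulfonimide) O=S(=O)(N(c1ccccc1)S(=O)(=O)C(F)(F)F)C(F)(F)F
Why: Equilibrating enolisation takes the doubly activated C9–H (α to C8=O and benzylic) and O-sulfonylation gives the styrene-type enol triflate (enol triflate formation), while the di-ortho-substituted aryl ketone at C5 stays untouched.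

Step 5
Reactants: 13 enol triflate; 14 carbon monoxide; 15 benzyl alcohol
Product: 16 benzyl 1-[(2R,3S)-3,5,7-tris(benzyloxy)-6,8-dibromochroman-2-yl]-3,4-bis(benzyloxy)-5-oxo-6,7-dihydro-5H-benzo[7]annulene-8-carboxylate
Conditions: Pd(OAc)2 (5 mol %), dppf (6 mol %), CO (1 atm), BnOH (5 equiv), Et3N, DMF, 45 °C
Reagents that add atoms: carbon monoxide [C-]#[O+]; benzyl alcohol OCc1ccccc1
Why: In this Pd(0)-catalysed alkoxycarbonylation of a vinyl triflate, oxidative addition into C–OTf at 45 °C is much faster than into the two electron-rich aryl bromides flanked by two ortho oxygens, and CO insertion followed by alcoholysis installs the C8 ester.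

Step 6
Reactants: 16 keto ester; 17 2-(phenylsulfonyl)-3-phenyloxaziridine
Product: 19 benzyl 1-[(2R,3S)-3,5,7-tris(benzyloxy)-6,8-dibromochroman-2-yl]-3,4-bis(benzyloxy)-6-hydroxy-5-oxo-6,7-dihydro-5H-benzo[7]annulene-8-carboxylate (C6 epimer mixture), via potassium enolate 18 (not isolated)
Conditions: KHMDS (1.1 equiv), THF, −78 °C; oxaziridine 17; aq NH4Cl
Reagents that add atoms: 2-(phenylsulfonyl)-3-phenyloxaziridine O=S(=O)(c1ccccc1)N1OC1c1ccccc1
Why: In this Davis enolate hydroxylation C6 is the only position α to a ketone, its potassium enolate attacks the oxaziridine oxygen, and the new C6 centre forms as an epimer mixture that step 7 erases.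

Step 7
Reactants: 19 acyloin
Product: 21 benzyl 1-[(2R,3S)-3,5,7-tris(benzyloxy)-6,8-dibromochroman-2-yl]-3,4-bis(benzyloxy)-6-hydroxy-5-oxo-5H-benzo[7]annulene-8-carboxylate, via 5,6-diketone 20 (not isolated)
Conditions: Dess–Martin periodinane, CH2Cl2, 0 °C → rt
Reagents that add atoms: none
Why: Dess–Martin oxidation of the acyloin gives 1,2-diketone 20, whose C7–H is both α-keto and allylic, so it enolises at once to the aromatic hydrogen-bonded tropolone tautomer 21.

Step 8
Reactants: 21 protected dibromo-benzotropolone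
Product: 22 theaflavic acid, 3,4,6-trihydroxy-5-oxo-1-[(2R,3S)-3,5,7-trihydroxychroman-2-yl]-5H-benzo[7]annulene-8-carboxylic acid (target)
Conditions: H2 (1 atm), 20 % Pd(OH)2/C, Et3N (2.2 equiv), THF/MeOH, rt; Sephadex LH-20
Reagents that add atoms: none
Why: Catalytic hydrogenolysis cleaves five benzyl ethers and the benzyl ester and hydrodehalogenates both A-ring C–Br bonds (Et3N traps HBr so no acid can epimerise C2), while the C2–O1 bond and the chelated benzotropolone are reduced far more slowly, so (2R,3S) is retained.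

## Compound list
1 | (+)-catechin, (2R,3S) | Oc1ccc(cc1O)[C@H]1Oc2cc(O)cc(O)c2C[C@@H]1O | starting material
2 | benzyl bromide | BrCc1ccccc1 | starting material
3 | penta-O-benzyl-(+)-catechin, (2R,3S) | C(c1ccccc1)Oc1ccc(cc1OCc1ccccc1)[C@H]1Oc2cc(OCc3ccccc3)cc(OCc3ccccc3)c2C[C@@H]1OCc1ccccc1 | intermediate
4 | N-bromosuccinimide | O=C1CCC(=O)N1Br | starting material
5 | 6,8,6'-tribromo-penta-O-benzylcatechin, (2R,3S) | C(c1ccccc1)Oc1cc(Br)c(cc1OCc1ccccc1)[C@H]1Oc2c(Br)c(OCc3ccccc3)c(Br)c(OCc3ccccc3)c2C[C@@H]1OCc1ccccc1 | intermediate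
6 | cyclopentane-1,3-dione | O=C1CCC(=O)C1 | starting material
7 | lithium 3-oxocyclopent-1-en-1-olate | [Li+].[O-]C1=CC(=O)CC1 | intermediate (not isolated)
8 | 5',6'-aryne of 6,8-dibromo-penta-O-benzylcatechin, (2R,3S) | C(c1ccccc1)OC1=C(OCc2ccccc2)C=C(C#C1)[C@H]1Oc2c(Br)c(OCc3ccccc3)c(Br)c(OCc3ccccc3)c2C[C@@H]1OCc1ccccc1 | intermediate (not isolated)
9 | lithium alkoxide of the cyclopentanone-fused benzocyclobutenol (C6'–CH and C5'–C(O⁻) bonds made; ring-fusion centres unassigned; chroman 2R,3S) | [Li+].[O-]C12CCC(=O)C1c1c([C@H]3Oc4c(Br)c(OCc5ccccc5)c(Br)c(OCc5ccccc5)c4C[C@@H]3OCc3ccccc3)cc(OCc3ccccc3)c(OCc3ccccc3)c12 | intermediate (not isolated)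
10 | ring-expanded benzo[7]annulene-5,8-dione, chroman (2R,3S) | O=C1CCC(=O)Cc2c1c(OCc1ccccc1)c(OCc1ccccc1)cc2[C@H]1Oc2c(Br)c(OCc3ccccc3)c(Br)c(OCc3ccccc3)c2C[C@@H]1OCc1ccccc1 | intermediate
11 | N-phenylbis(trifluoromethanesulfonimide) | O=S(=O)(N(c1ccccc1)S(=O)(=O)C(F)(F)F)C(F)(F)F | starting material
12 | potassium C8=C9 enolate of 10 | [K+].O=C1CCC([O-])=Cc2c1c(OCc1ccccc1)c(OCc1ccccc1)cc2[C@H]1Oc2c(Br)c(OCc3ccccc3)c(Br)c(OCc3ccccc3)c2C[C@@H]1OCc1ccccc1 | intermediate (not isolated)
13 | C8 enol triflate, chroman (2R,3S) | O=C1CCC(OS(=O)(=O)C(F)(F)F)=Cc2c1c(OCc1ccccc1)c(OCc1ccccc1)cc2[C@H]1Oc2c(Br)c(OCc3ccccc3)c(Br)c(OCc3ccccc3)c2C[C@@H]1OCc1ccccc1 | intermediate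
14 | carbon monoxide | [C-]#[O+] | starting material
15 | benzyl alcohol | OCc1ccccc1 | starting material
16 | C8 benzyl ester, 5-oxo-6,7-dihydro-5H-benzo[7]annulene, chroman (2R,3S) | O=C1CCC(C(=O)OCc3ccccc3)=Cc2c1c(OCc1ccccc1)c(OCc1ccccc1)cc2[C@H]1Oc2c(Br)c(OCc3ccccc3)c(Br)c(OCc3ccccc3)c2C[C@@H]1OCc1ccccc1 | intermediate
17 | 2-(phenylsulfonyl)-3-phenyloxaziridine (racemic) | O=S(=O)(c1ccccc1)N1OC1c1ccccc1 | starting material
18 | potassium C5=C6 enolate of 16 | [K+].[O-]C1=CCC(C(=O)OCc3ccccc3)=Cc2c1c(OCc1ccccc1)c(OCc1ccccc1)cc2[C@H]1Oc2c(Br)c(OCc3ccccc3)c(Br)c(OCc3ccccc3)c2C[C@@H]1OCc1ccccc1 | intermediate (not isolated)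
19 | 6-hydroxy-5-ketone (C6 epimers), chroman (2R,3S) | O=C1C(O)CC(C(=O)OCc3ccccc3)=Cc2c1c(OCc1ccccc1)c(OCc1ccccc1)cc2[C@H]1Oc2c(Br)c(OCc3ccccc3)c(Br)c(OCc3ccccc3)c2C[C@@H]1OCc1ccccc1 | intermediate
20 | 5,6-diketone, chroman (2R,3S) | O=C1C(=O)CC(C(=O)OCc3ccccc3)=Cc2c1c(OCc1ccccc1)c(OCc1ccccc1)cc2[C@H]1Oc2c(Br)c(OCc3ccccc3)c(Br)c(OCc3ccccc3)c2C[C@@H]1OCc1ccccc1 | intermediate (not isolated)
21 | protected dibromo-benzotropolone (free 6-OH), chroman (2R,3S) | O=C1C(O)=CC(C(=O)OCc3ccccc3)=Cc2c1c(OCc1ccccc1)c(OCc1ccccc1)cc2[C@H]1Oc2c(Br)c(OCc3ccccc3)c(Br)c(OCc3ccccc3)c2C[C@@H]1OCc1ccccc1 | intermediate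
22 | theaflavic acid, (2R,3S) | O=C(O)c1cc(O)c(=O)c2c(O)c(O)cc([C@H]3Oc4cc(O)cc(O)c4C[C@@H]3O)c2c1 | target

Total step count: 8. Longest linear sequence: 8 (1 → 22).

## Three steps most likely to fail

**Step 3, the aryne σ-insertion.**
- Excess LiTMP could turn 7 into its dianion, which would arylate at the γ-carbon and give a 5,7-dione. This is why 7 is pre-formed and the second LiTMP charge is added last and slowly.
- The aryne could be trapped by tetramethylpiperidine.
- The 3-OBn oxygen could attack the aryne, although this is disfavoured because it needs a trans-fused dihydrobenzofuran.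
- The bulky chroman next to C6' could erode the distal selectivity.
- Br/Li scrambling on ring A is harmless, because those positions end as C–H anyway.

The fallback avoids arynes altogether. It sets out from 5 and comes back to the route at 16, skipping steps 3–5.
- A site-selective Heck reaction runs at the least hindered 6'-bromide (Pd(OAc)2, P(o-tol)3, Et3N, DMF, 90 °C). The partner is dibenzyl 2-methylenepentanedioate F1, the Bu3P-catalysed head-to-tail dimer of commercial benzyl acrylate, and the product is the (E)-arylidene glutarate F2.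
- One equivalent of LiOH saponifies only the unconjugated ester to give the mono-acid F3.
- Oxalyl chloride gives the acid chloride F4.
- SnCl4 (CH2Cl2, −20 °C) closes the seven-membered ring by intramolecular Friedel–Crafts acylation at C5'. This is the only free position ortho to the chain, and ring A has no free C–H because of its bromines.

**Step 8, the global hydrogenolysis.** The tropolone C=C bonds or the benzylic C2–O1 bond may be reduced before the last benzyl ether (the secondary 3-OBn) and the hindered bromides have gone, and the free tropolone can poison the catalyst.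

The fallback uses no hydrogenation catalyst for the debenzylation. It sets out from 21 and comes back at 22.
- Homogeneous formate hydrodebromination (Pd(OAc)2/XPhos, HCO2K, DMF, 70 °C) gives the bromine-free hexabenzyl benzotropolone F7.
- BCl3 with pentamethylbenzene as cation scavenger (CH2Cl2, −78 → −30 °C) strips the five ethers and the ester by Lewis-acid debenzylation.

**Step 4, the regioselective enol triflate.** Kinetic deprotonation at the less hindered C7 or C6, or bis-triflation, would give isomeric triflates.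

The fallback does not rely on enolate regiochemistry. It sets out from 10 and comes back at 16.
- Hydrazine hydrate (EtOH, rt) condenses only with the unhindered dialkyl ketone C8 to give the C8 hydrazone F5.
- Barton iodination (I2, DBU, THF, 0 °C) gives the arene-conjugated C8 vinyl iodide F6.
- F6 is alkoxycarbonylated under the conditions of step 5. It adds to Pd(0) even faster than the triflate, which widens the margin over the aryl bromides.

## Further compounds
F1 | step 3 | dibenzyl 2-methylenepentanedioate | C=C(CCC(=O)OCc1ccccc1)C(=O)OCc1ccccc1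
F2 | step 3 | (E)-arylidene glutarate, Heck product at C6' of the 6,8-dibromo flavan, (2R,3S) | C(c1ccccc1)Oc1cc(/C=C(/C(=O)OCc2ccccc2)CCC(=O)OCc2ccccc2)c(cc1OCc1ccccc1)[C@H]1Oc2c(Br)c(OCc3ccccc3)c(Br)c(OCc3ccccc3)c2C[C@@H]1OCc1ccccc1
F3 | step 3 | mono-acid from F2 (saturated ester cleaved), (2R,3S) | C(c1ccccc1)Oc1cc(/C=C(/C(=O)OCc2ccccc2)CCC(=O)O)c(cc1OCc1ccccc1)[C@H]1Oc2c(Br)c(OCc3ccccc3)c(Br)c(OCc3ccccc3)c2C[C@@H]1OCc1ccccc1
F4 | step 3 | acid chloride of F3, (2R,3S) | C(c1ccccc1)Oc1cc(/C=C(/C(=O)OCc2ccccc2)CCC(=O)Cl)c(cc1OCc1ccccc1)[C@H]1Oc2c(Br)c(OCc3ccccc3)c(Br)c(OCc3ccccc3)c2C[C@@H]1OCc1ccccc1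
F5 | step 4 | C8 hydrazone of 10, (2R,3S) | O=C1CCC(=NN)Cc2c1c(OCc1ccccc1)c(OCc1ccccc1)cc2[C@H]1Oc2c(Br)c(OCc3ccccc3)c(Br)c(OCc3ccccc3)c2C[C@@H]1OCc1ccccc1
F6 | step 4 | C8 vinyl iodide, (2R,3S) | O=C1CCC(I)=Cc2c1c(OCc1ccccc1)c(OCc1ccccc1)cc2[C@H]1Oc2c(Br)c(OCc3ccccc3)c(Br)c(OCc3ccccc3)c2C[C@@H]1OCc1ccccc1
F7 | step 8 | bromine-free hexabenzyl benzotropolone, (2R,3S) | O=C1C(O)=CC(C(=O)OCc3ccccc3)=Cc2c1c(OCc1ccccc1)c(OCc1ccccc1)cc2[C@H]1Oc2cc(OCc3ccccc3)cc(OCc3ccccc3)c2C[C@@H]1OCc1ccccc1
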